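**Retrosynthetic overview** (germacrane numbering: C1=C10 Z, C4=C5 E, C3–OH, C6–O–C12 lactone, C8–OAng, C9–OAc, C11=C13)
1. The target is unveiled from a 3-O-TBDPS, 8-O-PMB, 9-O-TBS protected lactone by α-methylenation (C13), then C8 angeloylation, C9 acetylation and C3 desilylation.
2. Ring order: the ten-membered carbocycle is closed first, at C5–C6, by an intramolecular Nozaki–Hiyama–Kishi vinyl iodide/aldehyde coupling; the γ-lactone is closed second, by C6–O attack on the C12 tert-butyl ester.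
3. The open chain is joined at C1=C10 by a Z-selective Wittig reaction between an α-silyloxy methyl ketone (C6–C12 part) and a C1–C5 phosphonium ylide.
4. Ketone part: lipase desymmetrisation of 2-O-PMB-glycerol (C8), anti-selective vinyl cuprate addition (C7), chelation-controlled isopropenyl Grignard addition (C9), double oxidative cleavage.
5. Ylide part: ketoreductase reduction of a β-keto ester made from (E)-3-iodo-2-methylacrylic acid (C3 and the 4E vinyl iodide).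

Abbreviations in names: PMB = 4-methoxybenzyl, TBS = tert-butyldimethylsilyl, TBDPS = tert-butyldiphenylsilyl.
Assumption: the lipase acetylates 2-O-PMB-glycerol with the same sense as reported for 2-O-benzylglycerol and gives the (S)-monoacetate.

**Route**

Step 1
Reactants: 1 cis-2-phenyl-1,3-dioxan-5-ol
Product: 2 cis-5-(PMB-oxy)-2-phenyl-1,3-dioxane
Conditions: NaH, PMBCl, Bu4NI (cat.), THF/DMF, 0 °C → rt
Reagents that add atoms: 4-methoxybenzyl chloride, COc1ccc(CCl)cc1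
Why: Williamson etherification of the only free hydroxyl of an achiral acetal, so no stereochemical issue arises.

Step 2
Reactants: 2 cis-5-(PMB-oxy)-2-phenyl-1,3-dioxane
Product: 3 2-(PMB-oxy)propane-1,3-diol
Conditions: AcOH/H2O (4:1), 45 °C
Reagents that add atoms: none
Why: Acid hydrolysis of the benzylidene acetal leaves the PMB ether untouched and gives the prochiral 1,3-diol.

Step 3
Reactants: 3 2-(PMB-oxy)propane-1,3-diol
Product: 4 (2S)-3-hydroxy-2-(PMB-oxy)propyl acetate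
Conditions: lipase from Burkholderia cepacia (Amano lipase PS), vinyl acetate, t-BuOMe, 25 °C
Reagents that add atoms: vinyl acetate, C=COC(C)=O
Why: The lipase (a serine hydrolase) acylates only one of the two enantiotopic hydroxymethyl groups in an irreversible transesterification (enzymatic desymmetrisation), which creates the first stereocentre, the future C8, as the (S)-monoacetate.

Step 4
Reactants: 4 (2S)-3-hydroxy-2-(PMB-oxy)propyl acetate
Product: 5 (2R)-2-(PMB-oxy)-3-(TBDPS-oxy)propyl acetate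
Conditions: TBDPSCl, imidazole, CH2Cl2, 0 °C
Reagents that add atoms: tert-butyl(chloro)diphenylsilane, CC(C)(C)[Si](Cl)(c1ccccc1)c1ccccc1
Why: Silylation of the remaining primary hydroxyl under mild base locks in the enzymatic differentiation of the two arms (the silylated arm becomes C9) before acetyl migration can occur.

Step 5
Reactants: 5 (2R)-2-(PMB-oxy)-3-(TBDPS-oxy)propyl acetate
Product: 6 (2R)-2-(PMB-oxy)-3-(TBDPS-oxy)propan-1-ol
Conditions: K2CO3 (0.2 equiv), MeOH, 0 °C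
Reagents that add atoms: none
Why: Base-catalysed transesterification with methanol removes the acetate and frees the arm that becomes C7, while the silyl and PMB ethers stay.

Step 6
Reactants: 6 (2R)-2-(PMB-oxy)-3-(TBDPS-oxy)propan-1-ol
Product: 7 (2S)-2-(PMB-oxy)-3-(TBDPS-oxy)propanal
Conditions: Dess–Martin periodinane, CH2Cl2, 0 °C → rt
Reagents that add atoms: none
Why: Dess–Martin oxidation gives the α-alkoxy aldehyde under non-basic conditions, so the stereocentre is not epimerised.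

Step 7
Reactants: 7 (2S)-2-(PMB-oxy)-3-(TBDPS-oxy)propanal
Product: 8 tert-butyl (2E,4R)-4-(PMB-oxy)-5-(TBDPS-oxy)pent-2-enoate
Conditions: Ph3P=CHCO2t-Bu, CH2Cl2, rt
Reagents that add atoms: tert-butyl (triphenylphosphoranylidene)acetate, CC(C)(C)OC(=O)C=P(c1ccccc1)(c1ccccc1)c1ccccc1
Why: Wittig olefination with a stabilised ylide gives the E-enoate and is mild enough to keep the α-alkoxy stereocentre intact.

Step 8
Reactants: 8 tert-butyl (2E,4R)-4-(PMB-oxy)-5-(TBDPS-oxy)pent-2-enoate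
Product: 10 tert-butyl (3S,4R)-3-ethenyl-4-(PMB-oxy)-5-(TBDPS-oxy)pentanoate, via silyl ketene acetal 9 (not isolated)
Conditions: CH2=CHMgBr, CuBr·SMe2 (20 mol%), TMSCl, THF, −78 → −40 °C; then aq. NH4Cl
Reagents that add atoms: vinylmagnesium bromide, C=C[Mg]Br; chlorotrimethylsilane, C[Si](C)(C)Cl (atoms in 9 only)
Why: Copper-catalysed, TMSCl-accelerated conjugate addition places the vinyl group anti to the γ-PMB-oxy group (modified Felkin–Anh model for γ-alkoxy enoates), which sets C7 as 3S, and the silyl ketene acetal is hydrolysed on work-up.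

Step 9
Reactants: 10 tert-butyl (3S,4R)-3-ethenyl-4-(PMB-oxy)-5-(TBDPS-oxy)pentanoate
Product: 11 tert-butyl (3S,4R)-3-ethenyl-5-hydroxy-4-(PMB-oxy)pentanoate
Conditions: Bu4NF, AcOH, THF, 0 °C → rt
Reagents that add atoms: none
Why: Fluoride desilylation buffered with acetic acid frees the primary C9 hydroxyl without touching the tert-butyl ester or the PMB ether.

Step 10
Reactants: 11 tert-butyl (3S,4R)-3-ethenyl-5-hydroxy-4-(PMB-oxy)pentanoate
Product: 12 tert-butyl (3S,4R)-3-ethenyl-5-oxo-4-(PMB-oxy)pentanoate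
Conditions: Dess–Martin periodinane, CH2Cl2, rt
Reagents that add atoms: none
Why: Dess–Martin oxidation to the α-PMB-oxy aldehyde avoids base and therefore epimerisation at C8.

Step 11
Reactants: 12 tert-butyl (3S,4R)-3-ethenyl-5-oxo-4-(PMB-oxy)pentanoate
Product: 13 tert-butyl (3S,4R,5R)-3-ethenyl-5-hydroxy-6-methyl-4-(PMB-oxy)hept-6-enoate
Conditions: MgBr2·OEt2, CH2Cl2, −78 °C; then CH2=C(CH3)MgBr (THF), −78 °C; pH 7 buffer
Reagents that add atoms: isopropenylmagnesium bromide, CC(=C)[Mg]Br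
Why: Cram chelate-controlled Grignard addition, in which magnesium bridges the aldehyde oxygen and the α-PMB ether and the nucleophile attacks the face opposite to the C7 branch, gives the 8,9-syn alcohol (C9 as 5R).

Step 12
Reactants: 13 tert-butyl (3S,4R,5R)-3-ethenyl-5-hydroxy-6-methyl-4-(PMB-oxy)hept-6-enoate
Product: 14 tert-butyl (3S,4R,5R)-3-ethenyl-6-methyl-4-(PMB-oxy)-5-(TBS-oxy)hept-6-enoate
Conditions: TBSOTf, 2,6-lutidine, CH2Cl2, −78 °C
Reagents that add atoms: tert-butyldimethylsilyl triflate, CC(C)(C)[Si](C)(C)OS(=O)(=O)C(F)(F)F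
Why: Silyl triflate silylation protects the hindered secondary C9 hydroxyl at low temperature, where the tert-butyl ester is not attacked.

Step 13
Reactants: 14 tert-butyl (3S,4R,5R)-3-ethenyl-6-methyl-4-(PMB-oxy)-5-(TBS-oxy)hept-6-enoate
Product: 15 tert-butyl (3R,4R,5S)-3-formyl-6-oxo-4-(PMB-oxy)-5-(TBS-oxy)heptanoate
Conditions: OsO4 (2 mol%), NaIO4, 2,6-lutidine, dioxane/H2O (3:1), rt
Reagents that add atoms: OsO4, O=[Os](=O)(=O)=O (catalytic carrier of the oxygen atoms); sodium periodate, [Na+].[O-]I(=O)(=O)=O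
Why: Johnson–Lemieux oxidative cleavage turns the vinyl group into the C6 aldehyde and the isopropenyl group into the C10 methyl ketone in one operation, the lutidine buffer preventing epimerisation at C7.

Step 14
Reactants: 15 tert-butyl (3R,4R,5S)-3-formyl-6-oxo-4-(PMB-oxy)-5-(TBS-oxy)heptanoate
Product: 16 tert-butyl (3R,4R,5S)-3-(dimethoxymethyl)-6-oxo-4-(PMB-oxy)-5-(TBS-oxy)heptanoate
Conditions: HC(OMe)3, CeCl3·7H2O (cat.), MeOH, 0 °C → rt
Reagents that add atoms: trimethyl orthoformate, COC(OC)OC; methanol, CO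
Why: Lewis acid-catalysed acetalisation is chemoselective for the aldehyde over the hindered α-silyloxy ketone and masks C6 for the Wittig step.

Step 15
Reactants: 17 diethyl methylmalonate
Product: 18 diethyl 2-(diiodomethyl)-2-methylmalonate
Conditions: NaH, CHI3, Et2O, reflux
Reagents that add atoms: iodoform, IC(I)I
Why: The malonate anion is C-alkylated by iodoform (diiodocarbene pathway), installing the CHI2 group that becomes the vinyl iodide.

Step 16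
Reactants: 18 diethyl 2-(diiodomethyl)-2-methylmalonate
Product: 19 (2E)-3-iodo-2-methylprop-2-enoic acid
Conditions: KOH, EtOH/H2O, reflux; then HCl
Reagents that add atoms: potassium hydroxide, [K+].[OH-]
Why: Saponification followed by decarboxylative elimination of iodide gives the acrylic acid as the favoured E isomer, which fixes the later 4E ring olefin.

Step 17
Reactants: 19 (2E)-3-iodo-2-methylprop-2-enoic acid
Product: 21 ethyl (4E)-5-iodo-4-methyl-3-oxopent-4-enoate, via acyl imidazolide 20 (not isolated)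
Conditions: 1,1'-carbonyldiimidazole, THF, rt; then Mg(O2CCH2CO2Et)2, THF, 40 °C; 1 M HCl
Reagents that add atoms: magnesium bis(ethyl malonate), [Mg+2].CCOC(=O)CC(=O)[O-].CCOC(=O)CC(=O)[O-]; 1,1'-carbonyldiimidazole, O=C(n1ccnc1)n1ccnc1 (atoms in 20 only)
Why: Masamune–Brooks chain extension, in which the acyl imidazolide acylates the magnesium malonate and decarboxylation gives the β-keto ester.

Step 18
Reactants: 21 ethyl (4E)-5-iodo-4-methyl-3-oxopent-4-enoate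
Product: 22 ethyl (3S,4E)-3-hydroxy-5-iodo-4-methylpent-4-enoate
Conditions: ketoreductase (S-selective, from a commercial screening panel), NADP+ (cat.), i-PrOH, phosphate buffer pH 7, 30 °C
Reagents that add atoms: none
Why: The ketoreductase (an NADPH-dependent alcohol dehydrogenase) delivers hydride to one face of the ketone, with the cofactor recycled by isopropanol, which sets C3 as 3S without touching the vinyl iodide.

Step 19
Reactants: 22 ethyl (3S,4E)-3-hydroxy-5-iodo-4-methylpent-4-enoate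
Product: 23 ethyl (3S,4E)-5-iodo-4-methyl-3-(TBDPS-oxy)pent-4-enoate
Conditions: TBDPSCl, imidazole, DMF, rt
Reagents that add atoms: tert-butyl(chloro)diphenylsilane, CC(C)(C)[Si](Cl)(c1ccccc1)c1ccccc1
Why: Silylation of the secondary allylic alcohol with a robust group that survives every later step until the final deprotection.

Step 20
Reactants: 23 ethyl (3S,4E)-5-iodo-4-methyl-3-(TBDPS-oxy)pent-4-enoate
Product: 24 (3S,4E)-5-iodo-4-methyl-3-(TBDPS-oxy)pent-4-en-1-ol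
Conditions: i-Bu2AlH, CH2Cl2, −78 → 0 °C; aq. potassium sodium tartrate
Reagents that add atoms: none
Why: Hydride reduction of the ester to the primary alcohol, to which the vinyl iodide and the silyl ether are inert at low temperature.

Step 21
Reactants: 24 (3S,4E)-5-iodo-4-methyl-3-(TBDPS-oxy)pent-4-en-1-ol
Product: 25 (1E,3S)-1,5-diiodo-2-methyl-3-(TBDPS-oxy)pent-1-ene
Conditions: I2, PPh3, imidazole, CH2Cl2, 0 °C
Reagents that add atoms: iodine, II
Why: Appel-type iodination converts the primary alcohol into the iodide by SN2 displacement of the oxyphosphonium intermediate.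

Step 22
Reactants: 25 (1E,3S)-1,5-diiodo-2-methyl-3-(TBDPS-oxy)pent-1-ene
Product: 26 [(3S,4E)-5-iodo-4-methyl-3-(TBDPS-oxy)pent-4-en-1-yl]triphenylphosphonium iodide
Conditions: PPh3, MeCN, 80 °C
Reagents that add atoms: triphenylphosphine, c1ccc(cc1)P(c1ccccc1)c1ccccc1
Why: SN2 quaternisation of the phosphine by the primary alkyl iodide, in which the vinyl iodide does not take part.

Step 23
Reactants: 26 [(3S,4E)-5-iodo-4-methyl-3-(TBDPS-oxy)pent-4-en-1-yl]triphenylphosphonium iodide; 16 tert-butyl (3R,4R,5S)-3-(dimethoxymethyl)-6-oxo-4-(PMB-oxy)-5-(TBS-oxy)heptanoate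
Product: 28 tert-butyl (3R,4R,5R,6Z,9S,10E)-3-(dimethoxymethyl)-11-iodo-6,10-dimethyl-4-(PMB-oxy)-5-(TBS-oxy)-9-(TBDPS-oxy)undeca-6,10-dienoate, via phosphonium ylide 27 (not isolated)
Conditions: NaN(SiMe3)2, THF, −78 → 0 °C; then 16, −78 °C → rt
Reagents that add atoms: none
Why: Wittig olefination of an α-silyloxy methyl ketone by a non-stabilised ylide is Z-selective (the new chain ends up cis to the oxygenated carbon C9), giving the 1(10)Z trisubstituted olefin, and at −78 °C addition outruns enolisation so C9 is not epimerised.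

Step 24
Reactants: 28 tert-butyl (3R,4R,5R,6Z,9S,10E)-3-(dimethoxymethyl)-11-iodo-6,10-dimethyl-4-(PMB-oxy)-5-(TBS-oxy)-9-(TBDPS-oxy)undeca-6,10-dienoate
Product: 29 tert-butyl (3R,4R,5R,6Z,9S,10E)-3-formyl-11-iodo-6,10-dimethyl-4-(PMB-oxy)-5-(TBS-oxy)-9-(TBDPS-oxy)undeca-6,10-dienoate
Conditions: PPTS (cat.), acetone/H2O (9:1), 45 °C
Reagents that add atoms: water, O
Why: Mild acid hydrolysis of the dimethyl acetal releases the C6 aldehyde while the silyl ethers, the PMB ether and the tert-butyl ester survive.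

Step 25
Reactants: 29 tert-butyl (3R,4R,5R,6Z,9S,10E)-3-formyl-11-iodo-6,10-dimethyl-4-(PMB-oxy)-5-(TBS-oxy)-9-(TBDPS-oxy)undeca-6,10-dienoate
Product: 30 tert-butyl 2-[(1S,2R,3E,5S,7Z,9R,10R)-2-hydroxy-4,8-dimethyl-10-(PMB-oxy)-9-(TBS-oxy)-5-(TBDPS-oxy)cyclodeca-3,7-dien-1-yl]acetate
Conditions: CrCl2 (10 equiv), NiCl2 (2 mol%), DMSO/THF, rt, 2 mM, slow addition
Reagents that add atoms: none
Why: Intramolecular Nozaki–Hiyama–Kishi reaction, in which zerovalent nickel inserts into the C–I bond and the alkenyl group passes to trivalent chromium and adds to the aldehyde with retention of the E geometry, closes the ten-membered ring, and C6 is expected as 6R from a transition state that keeps the C6–O bond and the C7 side chain pseudo-equatorial (H6/H7 anti); this is substrate control and is not assured.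

Step 26
Reactants: 30 tert-butyl 2-[(1S,2R,3E,5S,7Z,9R,10R)-2-hydroxy-4,8-dimethyl-10-(PMB-oxy)-9-(TBS-oxy)-5-(TBDPS-oxy)cyclodeca-3,7-dien-1-yl]acetate
Product: 31 (3aS,4R,5R,6Z,9S,10E,11aR)-6,10-dimethyl-4-(PMB-oxy)-5-(TBS-oxy)-9-(TBDPS-oxy)-3a,4,5,8,9,11a-hexahydrocyclodeca[b]furan-2(3H)-one
Conditions: KOt-Bu (0.2 equiv), THF, 0 °C
Reagents that add atoms: none
Why: Alkoxide-catalysed intramolecular transesterification (5-exo lactonisation) of the C6 alkoxide onto the C12 tert-butyl ester closes the trans-fused γ-lactone with retention at C6 and C7.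

Step 27
Reactants: 31 (3aS,4R,5R,6Z,9S,10E,11aR)-6,10-dimethyl-4-(PMB-oxy)-5-(TBS-oxy)-9-(TBDPS-oxy)-3a,4,5,8,9,11a-hexahydrocyclodeca[b]furan-2(3H)-one
Product: 32 (3R,3aS,4R,5R,6Z,9S,10E,11aR)-3-[(dimethylamino)methyl]-6,10-dimethyl-4-(PMB-oxy)-5-(TBS-oxy)-9-(TBDPS-oxy)-3a,4,5,8,9,11a-hexahydrocyclodeca[b]furan-2(3H)-one
Conditions: LiN(i-Pr)2, THF, −78 °C; then CH2=NMe2+ I−, −78 → 0 °C
Reagents that add atoms: N,N-dimethylmethyleneiminium iodide, C=[N+](C)C.[I-]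
Why: The lactone enolate undergoes a Mannich reaction with the iminium salt on the face opposite to the C7–C8 bond, giving the trans α-aminomethyl lactone (this C11 configuration is lost in the next step).

Step 28
Reactants: 32 (3R,3aS,4R,5R,6Z,9S,10E,11aR)-3-[(dimethylamino)methyl]-6,10-dimethyl-4-(PMB-oxy)-5-(TBS-oxy)-9-(TBDPS-oxy)-3a,4,5,8,9,11a-hexahydrocyclodeca[b]furan-2(3H)-one
Product: 34 (3aS,4R,5R,6Z,9S,10E,11aR)-6,10-dimethyl-3-methylidene-4-(PMB-oxy)-5-(TBS-oxy)-9-(TBDPS-oxy)-3a,4,5,8,9,11a-hexahydrocyclodeca[b]furan-2(3H)-one, via trimethylammonium iodide 33 (not isolated)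
Conditions: MeI, MeOH, rt; then aq. NaHCO3/CH2Cl2, rt
Reagents that add atoms: iodomethane, CI (atoms in 33 only)
Why: N-methylation to the quaternary ammonium salt and base-induced β-elimination (Hofmann-type, E1cB) give the α-methylene lactone.

Step 29
Reactants: 34 (3aS,4R,5R,6Z,9S,10E,11aR)-6,10-dimethyl-3-methylidene-4-(PMB-oxy)-5-(TBS-oxy)-9-(TBDPS-oxy)-3a,4,5,8,9,11a-hexahydrocyclodeca[b]furan-2(3H)-one
Product: 35 (3aR,4R,5R,6Z,9S,10E,11aR)-4-hydroxy-6,10-dimethyl-3-methylidene-5-(TBS-oxy)-9-(TBDPS-oxy)-3a,4,5,8,9,11a-hexahydrocyclodeca[b]furan-2(3H)-one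
Conditions: DDQ, CH2Cl2/pH 7 buffer (10:1), 0 °C
Reagents that add atoms: none
Why: Oxidative PMB cleavage by DDQ (benzylic hydride abstraction, then hydrolysis) frees only the C8 hydroxyl, and the descriptor at C3a changes by priority only.

Step 30
Reactants: 35 (3aR,4R,5R,6Z,9S,10E,11aR)-4-hydroxy-6,10-dimethyl-3-methylidene-5-(TBS-oxy)-9-(TBDPS-oxy)-3a,4,5,8,9,11a-hexahydrocyclodeca[b]furan-2(3H)-one
Product: 36 (3aS,4R,5R,6Z,9S,10E,11aR)-6,10-dimethyl-3-methylidene-2-oxo-5-(TBS-oxy)-9-(TBDPS-oxy)-2,3,3a,4,5,8,9,11a-octahydrocyclodeca[b]furan-4-yl (2Z)-2-methylbut-2-enoate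
Conditions: angelic acid, 2,4,6-trichlorobenzoyl chloride, Et3N, toluene, rt; then 35, 80 °C
Reagents that add atoms: angelic acid, C/C=C(/C)C(=O)O
Why: Yamaguchi-type mixed anhydride esterification without a nucleophilic amine catalyst acylates the hindered C8 hydroxyl while keeping the Z geometry of the angelate, and C8 keeps its configuration because its C–O bond is not broken.

Step 31
Reactants: 36 (3aS,4R,5R,6Z,9S,10E,11aR)-6,10-dimethyl-3-methylidene-2-oxo-5-(TBS-oxy)-9-(TBDPS-oxy)-2,3,3a,4,5,8,9,11a-octahydrocyclodeca[b]furan-4-yl (2Z)-2-methylbut-2-enoate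
Product: 37 (3aS,4R,5R,6Z,9S,10E,11aR)-5-hydroxy-6,10-dimethyl-3-methylidene-2-oxo-9-(TBDPS-oxy)-2,3,3a,4,5,8,9,11a-octahydrocyclodeca[b]furan-4-yl (2Z)-2-methylbut-2-enoate
Conditions: HF·pyridine, pyridine, THF, 0 °C → rt
Reagents that add atoms: none
Why: HF·pyridine cleaves the secondary TBS ether much faster than the TBDPS ether and frees the C9 hydroxyl under mildly acidic conditions that do not induce acyl migration.

Step 32
Reactants: 37 (3aS,4R,5R,6Z,9S,10E,11aR)-5-hydroxy-6,10-dimethyl-3-methylidene-2-oxo-9-(TBDPS-oxy)-2,3,3a,4,5,8,9,11a-octahydrocyclodeca[b]furan-4-yl (2Z)-2-methylbut-2-enoate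
Product: 38 (3aS,4R,5R,6Z,9S,10E,11aR)-5-acetoxy-6,10-dimethyl-3-methylidene-2-oxo-9-(TBDPS-oxy)-2,3,3a,4,5,8,9,11a-octahydrocyclodeca[b]furan-4-yl (2Z)-2-methylbut-2-enoate
Conditions: Ac2O, pyridine, DMAP (cat.), CH2Cl2, 0 °C → rt
Reagents that add atoms: acetic anhydride, CC(=O)OC(C)=O
Why: DMAP-catalysed acetylation of the C9 hydroxyl at low temperature is fast enough to outrun angeloyl migration.

Step 33
Reactants: 38 (3aS,4R,5R,6Z,9S,10E,11aR)-5-acetoxy-6,10-dimethyl-3-methylidene-2-oxo-9-(TBDPS-oxy)-2,3,3a,4,5,8,9,11a-octahydrocyclodeca[b]furan-4-yl (2Z)-2-methylbut-2-enoate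
Product: 39 (3aS,4R,5R,6Z,9S,10E,11aR)-5-acetoxy-9-hydroxy-6,10-dimethyl-3-methylidene-2-oxo-2,3,3a,4,5,8,9,11a-octahydrocyclodeca[b]furan-4-yl (2Z)-2-methylbut-2-enoate
Conditions: Bu4NF, AcOH (1:1), THF, 0 °C → rt
Reagents that add atoms: none
Why: Fluoride desilylation buffered with acetic acid removes the TBDPS group from C3 without attacking the α-methylene lactone or the two esters, giving the target.

**Compound list**

1 | cis-2-phenyl-1,3-dioxan-5-ol (achiral) | O[C@@H]1CO[C@H](c2ccccc2)OC1 | starting material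
2 | cis-5-(PMB-oxy)-2-phenyl-1,3-dioxane | COc1ccc(CO[C@@H]2CO[C@H](c3ccccc3)OC2)cc1 | intermediate
3 | 2-(PMB-oxy)propane-1,3-diol | OCC(CO)OCc1ccc(OC)cc1 | intermediate
4 | (2S)-3-hydroxy-2-(PMB-oxy)propyl acetate | CC(=O)OC[C@@H](OCc1ccc(OC)cc1)CO | intermediate
5 | (2R)-2-(PMB-oxy)-3-(TBDPS-oxy)propyl acetate | CC(=O)OC[C@@H](OCc1ccc(OC)cc1)CO[Si](c1ccccc1)(c1ccccc1)C(C)(C)C | intermediate
6 | (2R)-2-(PMB-oxy)-3-(TBDPS-oxy)propan-1-ol | OC[C@@H](OCc1ccc(OC)cc1)CO[Si](c1ccccc1)(c1ccccc1)C(C)(C)C | intermediate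
7 | (2S)-2-(PMB-oxy)-3-(TBDPS-oxy)propanal | O=C[C@@H](OCc1ccc(OC)cc1)CO[Si](c1ccccc1)(c1ccccc1)C(C)(C)C | intermediate
8 | tert-butyl (2E,4R)-4-(PMB-oxy)-5-(TBDPS-oxy)pent-2-enoate | CC(C)(C)OC(=O)/C=C/[C@@H](OCc1ccc(OC)cc1)CO[Si](c1ccccc1)(c1ccccc1)C(C)(C)C | intermediate
9 | O-trimethylsilyl ketene acetal of ester 10 (E/Z mixture at the ketene acetal; other centres as in 10) | CC(C)(C)OC(O[Si](C)(C)C)=C[C@@H](C=C)[C@@H](OCc1ccc(OC)cc1)CO[Si](c1ccccc1)(c1ccccc1)C(C)(C)C | intermediate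
10 | tert-butyl (3S,4R)-3-ethenyl-4-(PMB-oxy)-5-(TBDPS-oxy)pentanoate | CC(C)(C)OC(=O)C[C@@H](C=C)[C@@H](OCc1ccc(OC)cc1)CO[Si](c1ccccc1)(c1ccccc1)C(C)(C)C | intermediate
11 | tert-butyl (3S,4R)-3-ethenyl-5-hydroxy-4-(PMB-oxy)pentanoate | CC(C)(C)OC(=O)C[C@@H](C=C)[C@@H](OCc1ccc(OC)cc1)CO | intermediate
12 | tert-butyl (3S,4R)-3-ethenyl-5-oxo-4-(PMB-oxy)pentanoate | CC(C)(C)OC(=O)C[C@@H](C=C)[C@@H](OCc1ccc(OC)cc1)C=O | intermediate
13 | tert-butyl (3S,4R,5R)-3-ethenyl-5-hydroxy-6-methyl-4-(PMB-oxy)hept-6-enoate | CC(C)(C)OC(=O)C[C@@H](C=C)[C@@H](OCc1ccc(OC)cc1)[C@H](O)C(C)=C | intermediate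
14 | tert-butyl (3S,4R,5R)-3-ethenyl-6-methyl-4-(PMB-oxy)-5-(TBS-oxy)hept-6-enoate | CC(C)(C)OC(=O)C[C@@H](C=C)[C@@H](OCc1ccc(OC)cc1)[C@H](O[Si](C)(C)C(C)(C)C)C(C)=C | intermediate
15 | tert-butyl (3R,4R,5S)-3-formyl-6-oxo-4-(PMB-oxy)-5-(TBS-oxy)heptanoate | CC(C)(C)OC(=O)C[C@@H](C=O)[C@@H](OCc1ccc(OC)cc1)[C@H](O[Si](C)(C)C(C)(C)C)C(C)=O | intermediate
16 | tert-butyl (3R,4R,5S)-3-(dimethoxymethyl)-6-oxo-4-(PMB-oxy)-5-(TBS-oxy)heptanoate | CC(C)(C)OC(=O)C[C@@H](C(OC)OC)[C@@H](OCc1ccc(OC)cc1)[C@H](O[Si](C)(C)C(C)(C)C)C(C)=O | intermediate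
17 | diethyl methylmalonate | CCOC(=O)C(C)C(=O)OCC | starting material
18 | diethyl 2-(diiodomethyl)-2-methylmalonate | CCOC(=O)C(C)(C(I)I)C(=O)OCC | intermediate
19 | (2E)-3-iodo-2-methylprop-2-enoic acid | OC(=O)/C(C)=C/I | intermediate
20 | (2E)-1-(imidazol-1-yl)-3-iodo-2-methylprop-2-en-1-one | O=C(/C(C)=C/I)n1ccnc1 | intermediate
21 | ethyl (4E)-5-iodo-4-methyl-3-oxopent-4-enoate | CCOC(=O)CC(=O)/C(C)=C/I | intermediate
22 | ethyl (3S,4E)-3-hydroxy-5-iodo-4-methylpent-4-enoate | CCOC(=O)C[C@H](O)/C(C)=C/I | intermediate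
23 | ethyl (3S,4E)-5-iodo-4-methyl-3-(TBDPS-oxy)pent-4-enoate | CCOC(=O)C[C@H](O[Si](c1ccccc1)(c1ccccc1)C(C)(C)C)/C(C)=C/I | intermediate
24 | (3S,4E)-5-iodo-4-methyl-3-(TBDPS-oxy)pent-4-en-1-ol | OCC[C@H](O[Si](c1ccccc1)(c1ccccc1)C(C)(C)C)/C(C)=C/I | intermediate
25 | (1E,3S)-1,5-diiodo-2-methyl-3-(TBDPS-oxy)pent-1-ene | ICC[C@H](O[Si](c1ccccc1)(c1ccccc1)C(C)(C)C)/C(C)=C/I | intermediate
26 | [(3S,4E)-5-iodo-4-methyl-3-(TBDPS-oxy)pent-4-en-1-yl]triphenylphosphonium iodide | [I-].c1ccccc1[P+](c1ccccc1)(c1ccccc1)CC[C@H](O[Si](c1ccccc1)(c1ccccc1)C(C)(C)C)/C(C)=C/I | intermediate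
27 | [(3S,4E)-5-iodo-4-methyl-3-(TBDPS-oxy)pent-4-en-1-ylidene]triphenylphosphorane | c1ccccc1P(c1ccccc1)(c1ccccc1)=CC[C@H](O[Si](c1ccccc1)(c1ccccc1)C(C)(C)C)/C(C)=C/I | intermediate
28 | tert-butyl (3R,4R,5R,6Z,9S,10E)-3-(dimethoxymethyl)-11-iodo-6,10-dimethyl-4-(PMB-oxy)-5-(TBS-oxy)-9-(TBDPS-oxy)undeca-6,10-dienoate | CC(C)(C)OC(=O)C[C@@H](C(OC)OC)[C@@H](OCc1ccc(OC)cc1)[C@H](O[Si](C)(C)C(C)(C)C)/C(C)=C\C[C@H](O[Si](c1ccccc1)(c1ccccc1)C(C)(C)C)/C(C)=C/I | intermediate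
29 | tert-butyl (3R,4R,5R,6Z,9S,10E)-3-formyl-11-iodo-6,10-dimethyl-4-(PMB-oxy)-5-(TBS-oxy)-9-(TBDPS-oxy)undeca-6,10-dienoate | CC(C)(C)OC(=O)C[C@@H](C=O)[C@@H](OCc1ccc(OC)cc1)[C@H](O[Si](C)(C)C(C)(C)C)/C(C)=C\C[C@H](O[Si](c1ccccc1)(c1ccccc1)C(C)(C)C)/C(C)=C/I | intermediate
30 | tert-butyl 2-[(1S,2R,3E,5S,7Z,9R,10R)-2-hydroxy-4,8-dimethyl-10-(PMB-oxy)-9-(TBS-oxy)-5-(TBDPS-oxy)cyclodeca-3,7-dien-1-yl]acetate | O[C@@H]1/C=C(\C)[C@@H](O[Si](c2ccccc2)(c2ccccc2)C(C)(C)C)C/C=C(/C)[C@@H](O[Si](C)(C)C(C)(C)C)[C@H](OCc2ccc(OC)cc2)[C@H]1CC(=O)OC(C)(C)C | intermediate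
31 | (3aS,4R,5R,6Z,9S,10E,11aR)-6,10-dimethyl-4-(PMB-oxy)-5-(TBS-oxy)-9-(TBDPS-oxy)-3a,4,5,8,9,11a-hexahydrocyclodeca[b]furan-2(3H)-one | O=C1O[C@@H]2/C=C(\C)[C@@H](O[Si](c3ccccc3)(c3ccccc3)C(C)(C)C)C/C=C(/C)[C@@H](O[Si](C)(C)C(C)(C)C)[C@H](OCc3ccc(OC)cc3)[C@H]2C1 | intermediate
32 | (3R,3aS,4R,5R,6Z,9S,10E,11aR)-3-[(dimethylamino)methyl]-6,10-dimethyl-4-(PMB-oxy)-5-(TBS-oxy)-9-(TBDPS-oxy)-3a,4,5,8,9,11a-hexahydrocyclodeca[b]furan-2(3H)-one | CN(C)C[C@@H]1C(=O)O[C@@H]2/C=C(\C)[C@@H](O[Si](c3ccccc3)(c3ccccc3)C(C)(C)C)C/C=C(/C)[C@@H](O[Si](C)(C)C(C)(C)C)[C@H](OCc3ccc(OC)cc3)[C@@H]12 | intermediate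
33 | N-methyl quaternary ammonium iodide of 32 (trimethylammoniomethyl lactone) | C[N+](C)(C)C[C@@H]1C(=O)O[C@@H]2/C=C(\C)[C@@H](O[Si](c3ccccc3)(c3ccccc3)C(C)(C)C)C/C=C(/C)[C@@H](O[Si](C)(C)C(C)(C)C)[C@H](OCc3ccc(OC)cc3)[C@@H]12.[I-] | intermediate
34 | (3aS,4R,5R,6Z,9S,10E,11aR)-6,10-dimethyl-3-methylidene-4-(PMB-oxy)-5-(TBS-oxy)-9-(TBDPS-oxy)-3a,4,5,8,9,11a-hexahydrocyclodeca[b]furan-2(3H)-one | C=C1C(=O)O[C@@H]2/C=C(\C)[C@@H](O[Si](c3ccccc3)(c3ccccc3)C(C)(C)C)C/C=C(/C)[C@@H](O[Si](C)(C)C(C)(C)C)[C@H](OCc3ccc(OC)cc3)[C@@H]12 | intermediate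
35 | (3aR,4R,5R,6Z,9S,10E,11aR)-4-hydroxy-6,10-dimethyl-3-methylidene-5-(TBS-oxy)-9-(TBDPS-oxy)-3a,4,5,8,9,11a-hexahydrocyclodeca[b]furan-2(3H)-one | C=C1C(=O)O[C@@H]2/C=C(\C)[C@@H](O[Si](c3ccccc3)(c3ccccc3)C(C)(C)C)C/C=C(/C)[C@@H](O[Si](C)(C)C(C)(C)C)[C@H](O)[C@@H]12 | intermediate
36 | (3aS,4R,5R,6Z,9S,10E,11aR)-6,10-dimethyl-3-methylidene-2-oxo-5-(TBS-oxy)-9-(TBDPS-oxy)-2,3,3a,4,5,8,9,11a-octahydrocyclodeca[b]furan-4-yl (2Z)-2-methylbut-2-enoate | C=C1C(=O)O[C@@H]2/C=C(\C)[C@@H](O[Si](c3ccccc3)(c3ccccc3)C(C)(C)C)C/C=C(/C)[C@@H](O[Si](C)(C)C(C)(C)C)[C@H](OC(=O)/C(C)=C\C)[C@@H]12 | intermediate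
37 | (3aS,4R,5R,6Z,9S,10E,11aR)-5-hydroxy-6,10-dimethyl-3-methylidene-2-oxo-9-(TBDPS-oxy)-2,3,3a,4,5,8,9,11a-octahydrocyclodeca[b]furan-4-yl (2Z)-2-methylbut-2-enoate | C=C1C(=O)O[C@@H]2/C=C(\C)[C@@H](O[Si](c3ccccc3)(c3ccccc3)C(C)(C)C)C/C=C(/C)[C@@H](O)[C@H](OC(=O)/C(C)=C\C)[C@@H]12 | intermediate
38 | (3aS,4R,5R,6Z,9S,10E,11aR)-5-acetoxy-6,10-dimethyl-3-methylidene-2-oxo-9-(TBDPS-oxy)-2,3,3a,4,5,8,9,11a-octahydrocyclodeca[b]furan-4-yl (2Z)-2-methylbut-2-enoate | C=C1C(=O)O[C@@H]2/C=C(\C)[C@@H](O[Si](c3ccccc3)(c3ccccc3)C(C)(C)C)C/C=C(/C)[C@@H](OC(C)=O)[C@H](OC(=O)/C(C)=C\C)[C@@H]12 | intermediate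
39 | (3aS,4R,5R,6Z,9S,10E,11aR)-5-acetoxy-9-hydroxy-6,10-dimethyl-3-methylidene-2-oxo-2,3,3a,4,5,8,9,11a-octahydrocyclodeca[b]furan-4-yl (2Z)-2-methylbut-2-enoate (CNP0265116.2) | C=C1C(=O)O[C@@H]2/C=C(\C)[C@@H](O)C/C=C(/C)[C@@H](OC(C)=O)[C@H](OC(=O)/C(C)=C\C)[C@@H]12 | target

**Step count and risks**

Total step count: 33 (steps 1–14 ketone part, 15–22 ylide part, 23–33 union and end game). Longest linear sequence: 25 steps (1–14, then 23–33).

The three steps most likely to fail: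

Step 25 (ring closure and C6 configuration). The macrocyclic coupling creates C6 under substrate control and may give mainly the C6 epimer or a mixture. The fallback sets out from the crude cyclisation product (30 together with its C6 epimer) and comes back at 30. The mixture is oxidised with Dess–Martin periodinane to the macrocyclic enone tert-butyl 2-[(1R,3E,5S,7Z,9R,10R)-4,8-dimethyl-2-oxo-10-(PMB-oxy)-9-(TBS-oxy)-5-(TBDPS-oxy)cyclodeca-3,7-dien-1-yl]acetate F3. F3 is then reduced with BH3·SMe2 and the Me-CBS oxazaborolidine (1-methyl-3,3-diphenyltetrahydropyrrolo[1,2-c][1,3,2]oxazaborole) antipode that gives 6R, both antipodes being tried once. C6 is thereby set under reagent control and the material re-enters as 30.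

Step 23 (Wittig union). The ylide may enolise ketone 16 or give an unsatisfactory Z:E ratio. The fallback sets out from iodide 25 and ketone 16 and comes back at 28. Iodide 25 is treated with Ph2P(O)Na (from Ph2P(O)H and NaH, THF) to give [(3S,4E)-5-iodo-4-methyl-3-(TBDPS-oxy)pent-4-en-1-yl](diphenyl)phosphane oxide F1. F1 is lithiated with LiN(i-Pr)2 at −78 °C and added to 16, and the β-hydroxy phosphine oxide diastereomers are separated on silica to give tert-butyl (3R,4R,5S,6S,7R,9S,10E)-3-(dimethoxymethyl)-7-(diphenylphosphoryl)-6-hydroxy-11-iodo-6,10-dimethyl-4-(PMB-oxy)-5-(TBS-oxy)-9-(TBDPS-oxy)undec-10-enoate F2. NaH in DMF then causes stereospecific syn-elimination (Horner–Wittig) of F2 to 28, so the olefin geometry is fixed by a separable intermediate and not by kinetic selectivity.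

Step 30 (angeloylation). The hindered C8 hydroxyl may not react, the angelate may isomerise to the tiglate on heating, or the free 8-hydroxy lactone may translactonise under the basic, hot conditions. The fallback sets out from 35 and comes back at 36. Alcohol 35 is esterified at room temperature with 2-[bis(2,2,2-trifluoroethoxy)phosphoryl]propanoic acid (DCC, DMAP, CH2Cl2) to give (3aS,4R,5R,6Z,9S,10E,11aR)-6,10-dimethyl-3-methylidene-2-oxo-5-(TBS-oxy)-9-(TBDPS-oxy)-2,3,3a,4,5,8,9,11a-octahydrocyclodeca[b]furan-4-yl 2-[bis(2,2,2-trifluoroethoxy)phosphoryl]propanoate F4 (mixture at the phosphonate carbon, which is of no consequence). A Still–Gennari olefination of F4 with acetaldehyde (KN(SiMe3)2, 18-crown-6, THF, −78 °C) then builds the Z-trisubstituted double bond of the angelate in place and gives 36.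

**Further compounds**

F1 | step 23 | [(3S,4E)-5-iodo-4-methyl-3-(TBDPS-oxy)pent-4-en-1-yl](diphenyl)phosphane oxide | O=P(c1ccccc1)(c1ccccc1)CC[C@H](O[Si](c1ccccc1)(c1ccccc1)C(C)(C)C)/C(C)=C/I
F2 | step 23 | tert-butyl (3R,4R,5S,6S,7R,9S,10E)-3-(dimethoxymethyl)-7-(diphenylphosphoryl)-6-hydroxy-11-iodo-6,10-dimethyl-4-(PMB-oxy)-5-(TBS-oxy)-9-(TBDPS-oxy)undec-10-enoate | CC(C)(C)OC(=O)C[C@@H](C(OC)OC)[C@@H](OCc1ccc(OC)cc1)[C@H](O[Si](C)(C)C(C)(C)C)[C@](C)(O)[C@@H](C[C@H](O[Si](c1ccccc1)(c1ccccc1)C(C)(C)C)/C(C)=C/I)P(=O)(c1ccccc1)c1ccccc1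
F3 | step 25 | tert-butyl 2-[(1R,3E,5S,7Z,9R,10R)-4,8-dimethyl-2-oxo-10-(PMB-oxy)-9-(TBS-oxy)-5-(TBDPS-oxy)cyclodeca-3,7-dien-1-yl]acetate | O=C1/C=C(\C)[C@@H](O[Si](c2ccccc2)(c2ccccc2)C(C)(C)C)C/C=C(/C)[C@@H](O[Si](C)(C)C(C)(C)C)[C@H](OCc2ccc(OC)cc2)[C@H]1CC(=O)OC(C)(C)C
F4 | step 30 | (3aS,4R,5R,6Z,9S,10E,11aR)-6,10-dimethyl-3-methylidene-2-oxo-5-(TBS-oxy)-9-(TBDPS-oxy)-2,3,3a,4,5,8,9,11a-octahydrocyclodeca[b]furan-4-yl 2-[bis(2,2,2-trifluoroethoxy)phosphoryl]propanoate (phosphonate carbon undefined) | C=C1C(=O)O[C@@H]2/C=C(\C)[C@@H](O[Si](c3ccccc3)(c3ccccc3)C(C)(C)C)C/C=C(/C)[C@@H](O[Si](C)(C)C(C)(C)C)[C@H](OC(=O)C(C)P(=O)(OCC(F)(F)F)OCC(F)(F)F)[C@@H]12
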